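## Analysis of the target

CNP0018313.0 (C30H22O15) is a linear chain of five benzene rings joined only by four diaryl ether oxygens and carrying eleven free phenolic hydroxyls. The rings are lettered A to E from the 3,5-dihydroxyphenoxy end, the ether oxygens O1 to O4 in the same direction, and C1 of each ring is the carbon on its ether oxygen nearer ring A. Ring A has OH on C3 and C5. Rings B and D carry their two ether oxygens on the adjacent carbons C1 and C6 and OH on C2 and C4. Ring C carries O2 on C1, O3 on C4 and OH on C2 and C6. Ring E has O4 on C1 and OH on C2, C4 and C6. There is no stereocentre and no ring other than the arenes, so the task is one of connectivity and hydroxyl differentiation only. Every ring is an electron-rich polyphenol that oxidises in air, above all under base, so the hydroxyls of rings A to D travel as methyl ethers to the last step. The difficulty is that each ether oxygen sits on at least one carbon flanked by two further oxygen substituents (C1 of rings B, C, D and E), and no ring carries an electron-withdrawing group, so each diaryl ether bond is both crowded and unactivated. The strategy rests on ring E: C1 (with O4), C2 and C6 correspond to the three carbons of an aryloxymalonate and C3, C4 and C5 to the three central carbons of a 3-oxoglutarate, so the most crowded ring can be grown around O4 and need not be joined as an arene.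

## Retrosynthetic reasoning

**23 to 22.** The eight O–CH3 bonds on rings A to D are cut last. Methyl ethers are the only masking groups that survive every earlier operation (copper couplings in hot base, peracid, hydrogenolysis, alkoxide at 110 °C). The forward step must cleave eight aryl methyl ethers, several of them flanked by aryloxy groups, without touching the four diaryl ether bonds.

**22 to 20 (through diacid 21).** The bonds from C3 and C5 of ring E to their carboxyl carbons are cut. The two ester groups are needed only as acidifying groups in the ring-forming step. A 2,4,6-trihydroxybenzoic acid loses its carboxyl group on mild heating, so they are traceless.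

**20 to 17 and 18 (key disconnection).** Ring E is opened at C2–C3 and C5–C6. This cut leaves O4 on an sp3 carbon of aryloxymalonate 17, and both fragments are symmetric, so no regiochemical question arises. The other possible cut, O4–C1 of ring E, would require an ether bond between a carbon flanked by two oxygens and a ring D oxygen that itself lies next to an aryloxy group, the worst of the four junctions. The forward reaction is a double C-acylation of oxoglutarate 18 by the two ester groups of 17, through acyclic adduct 19, followed by aromatisation.

**17 to 15 and 16.** The O4–C(sp3) bond is cut. The forward reaction is a plain phenoxide alkylation. Chloride 16 is preferred to the corresponding bromide, which can transfer positive halogen to so electron-rich a phenoxide.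

**15 to 13 (through formate 14).** The C6–O bond of ring D is traced back to a C6–CHO bond by oxygen insertion. The formyl group does two jobs: it later becomes the hydroxyl that carries O4, and before that it activates the neighbouring carbon for ether formation.

**13 to 11 and 12.** The O3–C1(ring D) bond is cut. C1 of ring D is crowded, but in bromo aldehyde 12 it bears the leaving group ortho to the formyl group, and the partner oxygen on C4 of ring C in phenol 11 is unhindered.

**11 to 10, then 10 to 8 and 9.** The benzyl group on the C4 oxygen of ring C is a placeholder for O3 and is cut first. Then the O1–C1(ring A) bond is cut. Here the crowding is placed on the nucleophile (phenol 8, hydroxyl on C1 of ring B), and ring A arrives as unhindered iodide 9.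

**8 to 6 (through formate 7), then 6 to 4 and 5.** The hydroxyl on C1 of ring B again comes from a formyl group. The O2–C6(ring B) bond is then cut so that the crowded ring C oxygen of phenol 4 is the nucleophile and C6 of ring B, with only the formyl group as ortho neighbour in 5, is the electrophile. The regioisomeric bromo aldehydes 5 and 12 thus decide whether a new ring is entered at its open carbon (ring B) or its crowded one (ring D).

**4 to 3 to 1.** Ring C is traced to diol 3 by cutting the benzyl ether on its unhindered oxygen, and 3 to aldehyde 1 by oxygen insertion into the aryl–CHO bond. The forward steps need selectivity only between a free and a doubly flanked hydroxyl.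

## Alternatives that were turned down

**Alternative 1:** Ring B would be assembled on 2,6-dichloro-1,4-benzoquinone A2, the disconnections being the C2–OCH3 and C6–O2 bonds of ring B. In the forward step an alkoxide and then the phenoxide of ring C phenol 4 each displace one chloride of A2 by conjugate addition–elimination. This gives 2-[4-(benzyloxy)-2,6-dimethoxyphenoxy]-6-methoxy-1,4-benzoquinone A1 in one flask.
- For: the crowded O2 bond forms without metal and at low temperature, with the hindered oxygen as nucleophile and a small, strongly electrophilic carbon as acceptor. For this one bond it is at least as dependable as the copper coupling of step 3, and cheaper.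
- Against: A1 holds ring B at the quinone level. After reduction, the hydroxyls on C1 and C4 of ring B must be told apart, the open one methylated and the crowded one arylated by ring A. The two substitutions on A2 are statistical, aryloxy–alkoxy exchange on the quinone is reversible, and the electron-rich phenoxide of 4 can reduce the quinone by electron transfer. The method reaches only ether carbons next to a quinone carbonyl carbon (C6 of rings B and D). C1 of rings B, D and E and both ether carbons of ring C would themselves be carbonyl carbons, so O1, O3 and the ring E side of O4 are out of reach.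
- Comparison: it needs about three operations per quinone-derived ring where the chosen plan needs two (coupling, oxidation), and it leaves ring E unsolved. The chosen plan gives up the one-flask assembly of ring B and offers instead an O4 bond made by alkylation at sp3 carbon and a ring E that needs no hydroxyl differentiation.

**Alternative 2:** The hydroxyls on C4 of rings B, D and E are traced back to acetyl groups: pentamer tris(acetate) A3 comes from pentamer triketone A4 (COCH3 on C4 of rings B, D and E, all other oxygens as methyl ethers). Earlier in that plan each acetyl group sits para to C1 of its ring and activates a fluoride there, so O1, O3 and O4 are made by nucleophilic aromatic substitution at exactly the crowded carbons. The forward key step is a threefold Baeyer–Villiger oxidation with a buffered peracid.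
- For: substitution para to an acyl group is the most dependable way to put an oxygen on a carbon flanked by two alkoxy groups. The ketone intermediates are electron-poor and robust. Ring E enters as one simple building block, so on O4 and on convergence this plan is stronger than the chosen one.
- Against: aryl methyl ketones react far more slowly with peracids than aldehydes, and three must go to completion on a molecule that contains ring A, a 3,5-dimethoxyphenyl ether that peracids hydroxylate. O2 is not covered, because C6 of ring B is meta to the acetyl group and ring C has none. Rings B and D need building blocks with fluoride, phenol oxygen and acetyl in fixed relation, each both nucleophile and electrophile and several steps from commerce.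
- Comparison: the route below borrows the idea in a milder form (formyl groups ortho to the reacting carbon, oxidised one at a time right after each coupling) but does not let ring E depend on it. In place of the convergent substitution at ring E, the chosen plan offers a ring E whose three hydroxyls appear without any oxidation of the finished pentamer.

**Alternative 3:** Ring A is disconnected at its C3–C4 bond, and the A–B dimer 5-[2-(benzyloxy)-4,6-dimethoxyphenoxy]benzene-1,3-diol A5 is traced back to 4-[2-(benzyloxy)-4,6-dimethoxyphenoxy]-6-methyl-2H-pyran-2-one A6. In the forward step a hindered lithium amide removes a proton from the C6 methyl group of A6. The carbanion attacks the lactone carbonyl carbon, the ring oxygen leaves as an enolate, and the product tautomerises to the resorcinol.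
- For: O1 would be made beforehand by metal-free addition–elimination at C4 of the pyranone with the crowded ring B oxygen as nucleophile. Ring A appears with free hydroxyls. The C–C bond formation is intramolecular, which is an advantage over the intermolecular double condensation of the chosen key step.
- Against: it builds the one ring that needs no building. Ring A is available as iodide 9 and goes onto phenol 8 in a single coupling (step 5). Methyl carbanions of such pyranones persist at low temperature, so the ring transformation needs forcing and competes with attack of base at C4 or C6 and loss of the aryloxide. The free resorcinol A5 must be masked again before any copper coupling. Rings C to E and O2 to O4 are untouched.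
- Comparison: the principle, an arene grown around a carbon that already carries the ether oxygen, is the same as in the chosen plan. The chosen plan applies it at ring E, where arylation is least promising, and saves the steps needed to make A6 and to re-protect A5.

Key step: step 10

Remark: compounds 5, 9, 12, 16 and 18 are taken to be catalogue compounds, and diol 3 is used at once because it oxidises in air.

## Route

Step 1
Reactants: 1 syringaldehyde (4-hydroxy-3,5-dimethoxybenzaldehyde)
Product: 3 2,6-dimethoxybenzene-1,4-diol, via aryl formate 2 (not isolated)
Conditions: 30% H2O2, NaOH, H2O–THF, 0 °C to rt, N2; aq. HCl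
Reagents that add atoms: hydrogen peroxide, OO
Why: Dakin oxidation: hydroperoxide adds to the aldehyde, the electron-rich para-hydroxyaryl group migrates to oxygen and formate 2 is hydrolysed in the alkaline medium; acidic work-up under nitrogen should keep the hydroquinone from going on to the quinone.

Step 2
Reactants: 3 2,6-dimethoxybenzene-1,4-diol
Product: 4 4-(benzyloxy)-2,6-dimethoxyphenol
Conditions: BnBr (1.0 equiv), K2CO3 (1.0 equiv), DMF, 0 °C to rt, N2
Reagents that add atoms: benzyl bromide, BrCc1ccccc1
Why: Williamson etherification; the C4 hydroxyl lies between two CH groups and is the more acidic one (two meta methoxy groups), whereas the C1 hydroxyl is flanked and hydrogen-bonded by two methoxy groups, so one equivalent of base and halide should alkylate the C4 oxygen.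

Step 3
Reactants: 4 4-(benzyloxy)-2,6-dimethoxyphenol; 5 2-bromo-4,6-dimethoxybenzaldehyde
Product: 6 2-[4-(benzyloxy)-2,6-dimethoxyphenoxy]-4,6-dimethoxybenzaldehyde
Conditions: CuI (10 mol %), picolinic acid (20 mol %), K3PO4, DMSO, 90 °C, Ar
Reagents that add atoms: none
Why: Ullmann-type diaryl ether synthesis forming O2; the crowding is on the phenoxide of 4, while the C–Br bond of 5 has the formyl group as its only ortho neighbour and is activated by it; the aldehyde has no α-hydrogen and should tolerate K3PO4.

Step 4
Reactants: 6 2-[4-(benzyloxy)-2,6-dimethoxyphenoxy]-4,6-dimethoxybenzaldehyde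
Product: 8 2-[4-(benzyloxy)-2,6-dimethoxyphenoxy]-4,6-dimethoxyphenol, via aryl formate 7 (not isolated)
Conditions: mCPBA, CH2Cl2, 0 °C to rt; then K2CO3 (cat.), MeOH, rt
Reagents that add atoms: mCPBA (3-chloroperoxybenzoic acid), O=C(OO)c1cccc(Cl)c1
Why: Baeyer–Villiger oxidation; the 2,4,6-trioxygenated aryl group migrates much faster than hydride, and mild methanolysis of formate 7 frees the hydroxyl on C1 of ring B; benzyl and methyl ethers are untouched.

Step 5
Reactants: 8 2-[4-(benzyloxy)-2,6-dimethoxyphenoxy]-4,6-dimethoxyphenol; 9 1-iodo-3,5-dimethoxybenzene
Product: 10 5-(benzyloxy)-2-[2-(3,5-dimethoxyphenoxy)-3,5-dimethoxyphenoxy]-1,3-dimethoxybenzene (A–B–C benzyl ether)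
Conditions: CuI (10 mol %), picolinic acid (20 mol %), K3PO4, DMSO, 100 °C, Ar
Reagents that add atoms: none
Why: Ullmann-type coupling forming O1 under conditions made for ortho,ortho'-disubstituted phenols; all crowding is on the phenoxide of 8, and iodide 9 is unhindered and slightly electron-poor at the reacting carbon because both methoxy groups are meta.

Step 6
Reactants: 10 A–B–C benzyl ether
Product: 11 4-[2-(3,5-dimethoxyphenoxy)-3,5-dimethoxyphenoxy]-3,5-dimethoxyphenol (A–B–C phenol)
Conditions: H2 (1 atm), 10% Pd/C, EtOAc–MeOH, rt
Reagents that add atoms: none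
Why: Hydrogenolysis of the benzyl ether; diaryl and methyl ethers are inert, and 10 contains no halogen or carbonyl group.

Step 7
Reactants: 11 A–B–C phenol; 12 2-bromo-3,5-dimethoxybenzaldehyde
Product: 13 2-{4-[2-(3,5-dimethoxyphenoxy)-3,5-dimethoxyphenoxy]-3,5-dimethoxyphenoxy}-3,5-dimethoxybenzaldehyde (A–B–C–D aldehyde)
Conditions: CuI (10 mol %), picolinic acid (20 mol %), K3PO4, DMSO, 100 °C, Ar
Reagents that add atoms: none
Why: Ullmann-type coupling forming O3; the phenoxide of 11 is unhindered, and insertion of copper into the crowded C–Br bond of 12 is helped by the ortho formyl group (ortho-carbonyl effect of copper-mediated aryl halide substitution).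

Step 8
Reactants: 13 A–B–C–D aldehyde
Product: 15 2-{4-[2-(3,5-dimethoxyphenoxy)-3,5-dimethoxyphenoxy]-3,5-dimethoxyphenoxy}-3,5-dimethoxyphenol (A–B–C–D phenol), via aryl formate 14 (not isolated)
Conditions: mCPBA, CH2Cl2, 0 °C to rt; then K2CO3 (cat.), MeOH, rt
Reagents that add atoms: mCPBA (3-chloroperoxybenzoic acid), O=C(OO)c1cccc(Cl)c1
Why: Baeyer–Villiger oxidation of a 2-aryloxybenzaldehyde, in which the ortho aryloxy donor favours aryl over hydride migration, followed by methanolysis of formate 14; low temperature and a small excess of peracid should spare the electron-rich rings.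

Step 9
Reactants: 15 A–B–C–D phenol; 16 diethyl chloromalonate
Product: 17 diethyl 2-(2-{4-[2-(3,5-dimethoxyphenoxy)-3,5-dimethoxyphenoxy]-3,5-dimethoxyphenoxy}-3,5-dimethoxyphenoxy)malonate
Conditions: K2CO3, acetone, reflux
Reagents that add atoms: none
Why: SN2 alkylation of a phenoxide by an α-halomalonate, the standard preparation of aryloxymalonates; it forms O4 at an sp3 carbon, where the ortho aryloxy group of ring D costs little.

Step 10
Reactants: 17 diethyl aryloxymalonate; 18 diethyl 3-oxopentanedioate (3 equiv)
Product: 20 diethyl 2,4,6-trihydroxy-5-(aryloxy)benzene-1,3-dicarboxylate (aryloxy = oxygen-linked residue of 15; pentamer diester), via acyclic triester 19 (not isolated)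
Conditions: NaOEt (3 equiv), EtOH, reflux; then toluene, 110 °C (EtOH distilled off), Ar; aq. HCl
Reagents that add atoms: none
Why: With base limited to the amount of 18, the more acidic oxoglutarate holds the negative charge and 17 stays protonated and electrophilic; the enolate of 18 is C-acylated by one ester group of 17 (Claisen condensation, C2–C3 of ring E) to give 19. The remaining CH2 of the oxoglutarate part of 19 then attacks the second ester group of the former malonate in a Dieckmann-type 6-exo-trig closure (C5–C6), which closes ring E. The resulting cyclohexane-1,3,5-trione tautomerises to the aromatic triol 20 and is deprotonated, which pulls the reversible sequence forward, as does removal of ethanol. The closest known reaction type is the cyclocondensation of malonic esters with 3-oxoglutaric esters to 2,4,6-trihydroxyisophthalates, whose parent is the self-condensation of sodiomalonic ester to the phloroglucinol tricarboxylate; here the malonate carries a 2-aryloxy group. No stereocentre is formed, since the two labile centres of 19 vanish on aromatisation. The step needs C- over O-acylation and cross- over self-condensation; both are secured thermodynamically, because enol esters or a pyranone from O-acylation and the quaternary adduct from attack of the malonate carbanion on 18 are reopened by ethoxide, and only the doubly C-acylated ring can aromatise. Both partners are symmetric, so there is no regiochemical choice, and the excess of 18 covers its own self-condensation. The rest of the molecule holds only aryl ethers, which are inert to alkoxide.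

Step 11
Reactants: 20 pentamer diester
Product: 22 2-(aryloxy)benzene-1,3,5-triol (aryloxy = oxygen-linked residue of 15; octa-O-methyl pentamer), via diacid 21 (not isolated)
Conditions: KOH, EtOH–H2O, reflux, Ar; then aq. HCl, 60 °C
Reagents that add atoms: none
Why: Saponification gives diacid 21, a 2,4,6-trihydroxybenzoic acid twice over, which loses both carboxyl groups on acidification and gentle warming by ipso protonation; exclusion of air protects the electron-rich triol.

Step 12
Reactants: 22 octa-O-methyl pentamer
Product: 23 CNP0018313.0 (target)
Conditions: BBr3 (excess), CH2Cl2, −78 °C to rt; H2O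
Reagents that add atoms: none
Why: Lewis acid-mediated cleavage of the eight aryl methyl ethers (coordination of boron to oxygen, bromide attack on methyl); the diaryl ether bonds offer no sp3 carbon for attack and should survive.

## Compound list

In the names of 17 and 19 to 22, "aryloxy" stands for 2-{4-[2-(3,5-dimethoxyphenoxy)-3,5-dimethoxyphenoxy]-3,5-dimethoxyphenoxy}-3,5-dimethoxyphenoxy.

1 | syringaldehyde (4-hydroxy-3,5-dimethoxybenzaldehyde) | COc1cc(C=O)cc(OC)c1O | starting material
2 | 4-hydroxy-3,5-dimethoxyphenyl formate | COc1cc(OC=O)cc(OC)c1O | intermediate (not isolated)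
3 | 2,6-dimethoxybenzene-1,4-diol | COc1cc(O)cc(OC)c1O | intermediate
4 | 4-(benzyloxy)-2,6-dimethoxyphenol | COc1cc(OCc2ccccc2)cc(OC)c1O | intermediate
5 | 2-bromo-4,6-dimethoxybenzaldehyde | COc1cc(Br)c(C=O)c(OC)c1 | starting material
6 | 2-[4-(benzyloxy)-2,6-dimethoxyphenoxy]-4,6-dimethoxybenzaldehyde | COc1cc(OC)c(C=O)c(Oc2c(OC)cc(OCc3ccccc3)cc2OC)c1 | intermediate
7 | 2-[4-(benzyloxy)-2,6-dimethoxyphenoxy]-4,6-dimethoxyphenyl formate | COc1cc(OC)c(OC=O)c(Oc2c(OC)cc(OCc3ccccc3)cc2OC)c1 | intermediate (not isolated)
8 | 2-[4-(benzyloxy)-2,6-dimethoxyphenoxy]-4,6-dimethoxyphenol | COc1cc(OC)c(O)c(Oc2c(OC)cc(OCc3ccccc3)cc2OC)c1 | intermediate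
9 | 1-iodo-3,5-dimethoxybenzene | COc1cc(I)cc(OC)c1 | starting material
10 | 5-(benzyloxy)-2-[2-(3,5-dimethoxyphenoxy)-3,5-dimethoxyphenoxy]-1,3-dimethoxybenzene | COc1cc(OC)cc(Oc2c(OC)cc(OC)cc2Oc2c(OC)cc(OCc3ccccc3)cc2OC)c1 | intermediate
11 | 4-[2-(3,5-dimethoxyphenoxy)-3,5-dimethoxyphenoxy]-3,5-dimethoxyphenol | COc1cc(OC)cc(Oc2c(OC)cc(OC)cc2Oc2c(OC)cc(O)cc2OC)c1 | intermediate
12 | 2-bromo-3,5-dimethoxybenzaldehyde | COc1cc(C=O)c(Br)c(OC)c1 | starting material
13 | 2-{4-[2-(3,5-dimethoxyphenoxy)-3,5-dimethoxyphenoxy]-3,5-dimethoxyphenoxy}-3,5-dimethoxybenzaldehyde | COc1cc(OC)cc(Oc2c(OC)cc(OC)cc2Oc2c(OC)cc(Oc3c(OC)cc(OC)cc3C=O)cc2OC)c1 | intermediate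
14 | 2-{4-[2-(3,5-dimethoxyphenoxy)-3,5-dimethoxyphenoxy]-3,5-dimethoxyphenoxy}-3,5-dimethoxyphenyl formate | COc1cc(OC)cc(Oc2c(OC)cc(OC)cc2Oc2c(OC)cc(Oc3c(OC)cc(OC)cc3OC=O)cc2OC)c1 | intermediate (not isolated)
15 | 2-{4-[2-(3,5-dimethoxyphenoxy)-3,5-dimethoxyphenoxy]-3,5-dimethoxyphenoxy}-3,5-dimethoxyphenol | COc1cc(OC)cc(Oc2c(OC)cc(OC)cc2Oc2c(OC)cc(Oc3c(OC)cc(OC)cc3O)cc2OC)c1 | intermediate
16 | diethyl chloromalonate | CCOC(=O)C(Cl)C(=O)OCC | starting material
17 | diethyl 2-(aryloxy)malonate | COc1cc(OC)cc(Oc2c(OC)cc(OC)cc2Oc2c(OC)cc(Oc3c(OC)cc(OC)cc3OC(C(=O)OCC)C(=O)OCC)cc2OC)c1 | intermediate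
18 | diethyl 3-oxopentanedioate | CCOC(=O)CC(=O)CC(=O)OCC | starting material
19 | triethyl 1-(aryloxy)-2,4-dioxopentane-1,3,5-tricarboxylate (enolised; its two centres are configurationally labile and undefined) | COc1cc(OC)cc(Oc2c(OC)cc(OC)cc2Oc2c(OC)cc(Oc3c(OC)cc(OC)cc3OC(C(=O)OCC)C(=O)C(C(=O)OCC)C(=O)CC(=O)OCC)cc2OC)c1 | intermediate (not isolated)
20 | diethyl 2,4,6-trihydroxy-5-(aryloxy)benzene-1,3-dicarboxylate | COc1cc(OC)cc(Oc2c(OC)cc(OC)cc2Oc2c(OC)cc(Oc3c(OC)cc(OC)cc3Oc3c(O)c(C(=O)OCC)c(O)c(C(=O)OCC)c3O)cc2OC)c1 | intermediate
21 | 2,4,6-trihydroxy-5-(aryloxy)benzene-1,3-dicarboxylic acid | COc1cc(OC)cc(Oc2c(OC)cc(OC)cc2Oc2c(OC)cc(Oc3c(OC)cc(OC)cc3Oc3c(O)c(C(=O)O)c(O)c(C(=O)O)c3O)cc2OC)c1 | intermediate (not isolated)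
22 | 2-(aryloxy)benzene-1,3,5-triol | COc1cc(OC)cc(Oc2c(OC)cc(OC)cc2Oc2c(OC)cc(Oc3c(OC)cc(OC)cc3Oc3c(O)cc(O)cc3O)cc2OC)c1 | intermediate
23 | CNP0018313.0 | Oc1cc(O)cc(Oc2c(O)cc(O)cc2Oc2c(O)cc(Oc3c(O)cc(O)cc3Oc3c(O)cc(O)cc3O)cc2O)c1 | target

## Step count and least certain steps

Total: 12 steps. Longest linear sequence: 12 steps (1 to 23).

**Step 10 (key step).** The aryloxymalonate may sit largely as its unreactive enolate, so that self-condensation of 18 and ethoxide-induced loss of an ethoxycarbonyl group from 17 outrun the cross-condensation. O-acylation to a pyranone that does not reopen is a second possible failure. The fallback gives up ring synthesis for a three-plus-two ether coupling with intermediates already in hand. It sets out from 11 and 8 and returns at 23. Phenol 11 is converted with Tf2O and pyridine into 4-[2-(3,5-dimethoxyphenoxy)-3,5-dimethoxyphenoxy]-3,5-dimethoxyphenyl trifluoromethanesulfonate F1. A palladium-catalysed C–O coupling (Pd(OAc)2, a di-tert-butyl biaryl phosphine, K3PO4, toluene, 100 °C) joins F1 to the crowded phenol 8, which here serves as a ring D–ring E unit with its benzyl-protected ring becoming ring E. This gives the deca-O-methyl pentamer benzyl ether F2. Hydrogenolysis over Pd/C gives the deca-O-methyl pentamer phenol F3, and BBr3 cleaves its ten methyl ethers to 23.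

**Step 7.** Insertion of copper into the doubly ortho-substituted C–Br bond may be slow, and the aldehyde may be lost to base-induced disproportionation or to reduction of the halide before coupling occurs. The fallback uses the carboxylate-directed form of the Ullmann reaction. It sets out from 11 and 12 and returns at 13. Aldehyde 12 is oxidised (NaClO2, NaH2PO4, 2-methyl-2-butene) to 2-bromo-3,5-dimethoxybenzoic acid F4. F4 couples with 11 (CuI cat., K2CO3, DMF, 120 °C) to give the A–B–C–D carboxylic acid F5. BH3·THF reduces F5 to the A–B–C–D benzyl alcohol F6, and MnO2 oxidises F6 to 13.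

**Step 5.** Crowding around the phenoxide oxygen may slow the C–O bond-forming step, so that reduction or homocoupling of 9 and oxidation of the electron-rich phenoxide take over. The fallback is a Chan–Lam oxidative coupling, which uses a nucleophilic aryl donor and divalent copper at room temperature: 8 with (3,5-dimethoxyphenyl)boronic acid, Cu(OAc)2, pyridine, 4 Å molecular sieves, CH2Cl2, air. It sets out from 8 and returns at 10 with no new intermediate.

**Step 12.** Cleavage of the methyl ethers flanked by aryloxy groups may stay incomplete, and the free undecaphenol may be oxidised during aqueous work-up and chromatography. The fallback avoids isolating the free phenol. It sets out from 22 and returns at 23. The crude demethylation product is acetylated (Ac2O, pyridine) to the undecaacetate F7, which is stable to air and can be purified on silica. Acid methanolysis (HCl, MeOH, Ar) then gives 23.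

## Further compounds

F1 | step 10 | 4-[2-(3,5-dimethoxyphenoxy)-3,5-dimethoxyphenoxy]-3,5-dimethoxyphenyl trifluoromethanesulfonate | COc1cc(OC)cc(Oc2c(OC)cc(OC)cc2Oc2c(OC)cc(OS(=O)(=O)C(F)(F)F)cc2OC)c1
F2 | step 10 | deca-O-methyl pentamer, benzyl ether on C4 of ring E | COc1cc(OC)cc(Oc2c(OC)cc(OC)cc2Oc2c(OC)cc(Oc3c(OC)cc(OC)cc3Oc3c(OC)cc(OCc4ccccc4)cc3OC)cc2OC)c1
F3 | step 10 | deca-O-methyl pentamer, free hydroxyl on C4 of ring E | COc1cc(OC)cc(Oc2c(OC)cc(OC)cc2Oc2c(OC)cc(Oc3c(OC)cc(OC)cc3Oc3c(OC)cc(O)cc3OC)cc2OC)c1
F4 | step 7 | 2-bromo-3,5-dimethoxybenzoic acid | COc1cc(C(=O)O)c(Br)c(OC)c1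
F5 | step 7 | 2-{4-[2-(3,5-dimethoxyphenoxy)-3,5-dimethoxyphenoxy]-3,5-dimethoxyphenoxy}-3,5-dimethoxybenzoic acid | COc1cc(OC)cc(Oc2c(OC)cc(OC)cc2Oc2c(OC)cc(Oc3c(OC)cc(OC)cc3C(=O)O)cc2OC)c1
F6 | step 7 | (2-{4-[2-(3,5-dimethoxyphenoxy)-3,5-dimethoxyphenoxy]-3,5-dimethoxyphenoxy}-3,5-dimethoxyphenyl)methanol | COc1cc(OC)cc(Oc2c(OC)cc(OC)cc2Oc2c(OC)cc(Oc3c(OC)cc(OC)cc3CO)cc2OC)c1
F0 | step 5 | none | none
F7 | step 12 | undecaacetate of the target | CC(=O)Oc1cc(OC(C)=O)cc(Oc2c(OC(C)=O)cc(OC(C)=O)cc2Oc2c(OC(C)=O)cc(Oc3c(OC(C)=O)cc(OC(C)=O)cc3Oc3c(OC(C)=O)cc(OC(C)=O)cc3OC(C)=O)cc2OC(C)=O)c1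
A1 | alternative 1 | 2-[4-(benzyloxy)-2,6-dimethoxyphenoxy]-6-methoxy-1,4-benzoquinone | COC1=CC(=O)C=C(Oc2c(OC)cc(OCc3ccccc3)cc2OC)C1=O
A2 | alternative 1 | 2,6-dichloro-1,4-benzoquinone | O=C1C=C(Cl)C(=O)C(Cl)=C1
A3 | alternative 2 | pentamer tris(acetate), acetoxy on C4 of rings B, D and E | COc1cc(OC)cc(Oc2c(OC)cc(OC(C)=O)cc2Oc2c(OC)cc(Oc3c(OC)cc(OC(C)=O)cc3Oc3c(OC)cc(OC(C)=O)cc3OC)cc2OC)c1
A4 | alternative 2 | pentamer triketone, acetyl on C4 of rings B, D and E | COc1cc(OC)cc(Oc2c(OC)cc(C(C)=O)cc2Oc2c(OC)cc(Oc3c(OC)cc(C(C)=O)cc3Oc3c(OC)cc(C(C)=O)cc3OC)cc2OC)c1
A5 | alternative 3 | 5-[2-(benzyloxy)-4,6-dimethoxyphenoxy]benzene-1,3-diol | Oc1cc(O)cc(Oc2c(OC)cc(OC)cc2OCc2ccccc2)c1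
A6 | alternative 3 | 4-[2-(benzyloxy)-4,6-dimethoxyphenoxy]-6-methyl-2H-pyran-2-one | CC1=CC(Oc2c(OC)cc(OC)cc2OCc2ccccc2)=CC(=O)O1
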